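Assumption: compounds 1, 4, 9, 16, 25 and 27 are taken as purchasable; 4 (derived from D-malic acid) and 9 (from cellulose-derived levoglucosenone) are the only chiral purchases.

**Retrosynthetic overview**
1. Target 31 ⇐ furan 29 by sensitised singlet-oxygen opening of the 2-methylfuran, which delivers the ring ketone, the acetyl group and the Z-alkene together; enol ester ⇐ E-alkenyl boronate + acid 27 ⇐ terminal vinyl.
2. Seven-membered ring ⇐ bromofuran enynol 22 by directed hydroalumination and intramolecular Pd coupling (C8–C8a).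
3. 22 ⇐ alkynyl tetrahydrofuran 19 by zinc ring opening (frees the C6 hydroxyl and the vinyl group) and furan bromination; C6 ⇐ oxocarbenium alkynylation.
4. Quaternary C5 ⇐ two lactone enolate alkylations (iodide 8, then MeI); C4 ⇐ nickel-electrocatalysed conjugate addition of bromofuran 3 to butenolide 9 (the key C–C bond, from which all ring stereocentres are relayed).
5. Ring order: lactone (bought) → tetrahydrofuran → opened → cycloheptene closed onto the furan → furan opened last.

**Step 1**
Reactants: 1 4-bromofuran-2-carbaldehyde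
Product: 3 4-bromo-2-methylfuran, via 4-bromofuran-2-carbaldehyde hydrazone 2 (not isolated)
Conditions: N2H4·H2O, diethylene glycol, 100 °C; then KOH, 150 → 190 °C, product distilled out
Reagents that add atoms: none
Why: Wolff–Kishner (Huang-Minlon) reduction turns the formyl group into the methyl group that later becomes the acetyl methyl, leaving the bromide untouched.

**Step 2**
Reactants: 4 (R)-3-hydroxydihydrofuran-2(3H)-one
Product: 5 (R)-3-[(tert-butyldimethylsilyl)oxy]dihydrofuran-2(3H)-one
Conditions: TBSCl, imidazole, DMF, 0 → 25 °C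
Reagents that add atoms: tert-butyldimethylsilyl chloride, CC(C)(C)[Si](C)(C)Cl
Why: Standard silyl ether formation protects the purchased carbinol stereocentre (the side-chain R centre of the target) without touching it.

**Step 3**
Reactants: 5 (R)-3-[(tert-butyldimethylsilyl)oxy]dihydrofuran-2(3H)-one
Product: 6 (3R)-3-[(tert-butyldimethylsilyl)oxy]-5-hydroxypentan-2-one (present largely as its cyclic hemiketal)
Conditions: MeLi (1.05 equiv), THF, −78 °C; then H2O
Reagents that add atoms: methyllithium, [Li]C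
Why: Mono-addition of an organolithium to a lactone, which stops at the lithium hemiketal at −78 °C so the methyl ketone is released only on quench.

**Step 4**
Reactants: 6 (3R)-3-[(tert-butyldimethylsilyl)oxy]-5-hydroxypentan-2-one
Product: 7 (R)-3-[(tert-butyldimethylsilyl)oxy]-4-methylpent-4-en-1-ol
Conditions: Ph3PCH3Br, n-BuLi, THF, 0 °C; then 6, −78 → 25 °C
Reagents that add atoms: methylenetriphenylphosphorane, C=P(c1ccccc1)(c1ccccc1)c1ccccc1
Why: Wittig methylenation of the open ketone tautomer builds the isopropenyl group; the lithium counter-ion and low temperature limit epimerisation next to the ketone and silyl migration.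

**Step 5**
Reactants: 7 (R)-3-[(tert-butyldimethylsilyl)oxy]-4-methylpent-4-en-1-ol
Product: 8 (R)-tert-butyl[(5-iodo-2-methylpent-1-en-3-yl)oxy]dimethylsilane
Conditions: I2, PPh3, imidazole, CH2Cl2, 0 °C
Reagents that add atoms: iodine, II
Why: Appel-type iodination of the primary alcohol gives the side-chain electrophile with the stereocentre untouched.

**Step 6**
Reactants: 9 (S)-5-(hydroxymethyl)furan-2(5H)-one; 3 4-bromo-2-methylfuran
Product: 10 (4R,5S)-5-(hydroxymethyl)-4-(5-methylfuran-3-yl)dihydrofuran-2(3H)-one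
Conditions: undivided cell, Fe anode (sacrificial), Ni-foam cathode, NiBr2(bpy) (10 mol %), n-Bu4NBr, DMF/pyridine 9:1, constant current (2.2 F per mol of 3), 25–40 °C; 3 (2 equiv)
Reagents that add atoms: none
Why: Nickel-catalysed electroreductive conjugate arylation, in which cathodically formed zerovalent nickel inserts into the carbon–bromine bond and the furyl–nickel adds 1,4 to the butenolide anti to the C5 hydroxymethyl group, so the new C4 centre (trans) is set by the purchased C5 centre.

**Step 7**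
Reactants: 10 (4R,5S)-5-(hydroxymethyl)-4-(5-methylfuran-3-yl)dihydrofuran-2(3H)-one
Product: 11 [(2S,3R)-3-(5-methylfuran-3-yl)-5-oxotetrahydrofuran-2-yl]methyl 4-methylbenzenesulfonate
Conditions: TsCl, pyridine, DMAP (cat.), CH2Cl2, 0 → 25 °C
Reagents that add atoms: 4-methylbenzenesulfonyl chloride, Cc1ccc(cc1)S(=O)(=O)Cl
Why: Sulfonylation installs the leaving group for the later ring opening; it is introduced only on the saturated lactone, where γ-deprotonation and elimination are no longer possible.

**Step 8**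
Reactants: 11 [(2S,3R)-3-(5-methylfuran-3-yl)-5-oxotetrahydrofuran-2-yl]methyl 4-methylbenzenesulfonate; 8 (R)-tert-butyl[(5-iodo-2-methylpent-1-en-3-yl)oxy]dimethylsilane
Product: 12 [(2S,3R,4S)-4-{(3R)-3-[(tert-butyldimethylsilyl)oxy]-4-methylpent-4-en-1-yl}-3-(5-methylfuran-3-yl)-5-oxotetrahydrofuran-2-yl]methyl 4-methylbenzenesulfonate
Conditions: LiN(i-Pr)2 (1.1 equiv), THF, −78 °C; 8 (1.5 equiv), DMPU, −78 → −30 °C
Reagents that add atoms: none
Why: Lithium lactone enolate alkylation (SN2) with the primary iodide, which enters anti to the neighbouring furyl group; this configuration is overwritten in step 9.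

**Step 9**
Reactants: 12 mono-alkylated lactone
Product: 13 [(2S,3S,4R)-4-{(3R)-3-[(tert-butyldimethylsilyl)oxy]-4-methylpent-4-en-1-yl}-4-methyl-3-(5-methylfuran-3-yl)-5-oxotetrahydrofuran-2-yl]methyl 4-methylbenzenesulfonate
Conditions: LiN(i-Pr)2 (1.3 equiv), THF, −78 → −40 °C; MeI, DMPU, −78 → −20 °C
Reagents that add atoms: iodomethane, CI
Why: Second enolate alkylation, in which MeI approaches the planar enolate anti to the adjacent furyl group, so methyl ends trans and the side chain cis to furyl; the quaternary centre is thereby set by the furyl-bearing centre.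

**Step 10**
Reactants: 13 quaternary lactone
Product: 15 [(2S,3S,4R)-5-acetoxy-4-{(3R)-3-[(tert-butyldimethylsilyl)oxy]-4-methylpent-4-en-1-yl}-4-methyl-3-(5-methylfuran-3-yl)tetrahydrofuran-2-yl]methyl 4-methylbenzenesulfonate (both C5 epimers), via diisobutylaluminium lactol alkoxide 14 (not isolated)
Conditions: i-Bu2AlH (1.2 equiv), CH2Cl2, −78 °C; then pyridine, DMAP, Ac2O, −78 → 0 °C
Reagents that add atoms: acetic anhydride, CC(=O)OC(C)=O
Why: Reductive acetylation (hydride reduction of the lactone and in situ O-acylation of the aluminium hemiacetal) gives the α-acetoxy ether without over-reduction; the anomeric mixture is irrelevant.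

**Step 11**
Reactants: 15 lactol acetate; 16 tert-butyldimethyl(prop-2-yn-1-yloxy)silane
Product: 19 [(2S,3R,4R,5R)-5-{3-[(tert-butyldimethylsilyl)oxy]prop-1-yn-1-yl}-4-{(3R)-3-[(tert-butyldimethylsilyl)oxy]-4-methylpent-4-en-1-yl}-4-methyl-3-(5-methylfuran-3-yl)tetrahydrofuran-2-yl]methyl 4-methylbenzenesulfonate, via lithium acetylide 17 (not isolated), via alkynyldimethylalane 18 (not isolated)
Conditions: 16 (3 equiv), n-BuLi, toluene, −78 → 0 °C; Me2AlCl, 0 °C; then 15, CH2Cl2, −40 → 0 °C
Reagents that add atoms: none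
Why: C-glycosylation-type oxocarbenium alkynylation, in which the Lewis-acidic alane ionises the acetate and delivers the alkynyl group by inside attack on the envelope cation on the face opposite the furyl group and the side chain (the face carrying methyl), giving the 3,5-trans product and setting the carbinol carbon from the furyl-bearing centre.

**Step 12**
Reactants: 19 alkynyl tetrahydrofuran
Product: 21 (4R,5R,6R)-1-[(tert-butyldimethylsilyl)oxy]-5-{(3R)-3-[(tert-butyldimethylsilyl)oxy]-4-methylpent-4-en-1-yl}-5-methyl-6-(5-methylfuran-3-yl)oct-7-en-2-yn-4-ol, via 2-(iodomethyl)tetrahydrofuran 20 (not isolated)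
Conditions: NaI (5 equiv), DMF, 70 °C; then Zn dust (10 equiv), 70 °C; aq NH4Cl
Reagents that add atoms: none
Why: Finkelstein exchange then zinc-mediated reductive β-elimination (Boord/Vasella type) opens the tetrahydrofuran, releasing the terminal vinyl group and the free secondary alcohol with its configuration intact.

**Step 13**
Reactants: 21 enynol
Product: 22 (4R,5R,6R)-6-(2-bromo-5-methylfuran-3-yl)-1-[(tert-butyldimethylsilyl)oxy]-5-{(3R)-3-[(tert-butyldimethylsilyl)oxy]-4-methylpent-4-en-1-yl}-5-methyloct-7-en-2-yn-4-ol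
Conditions: N-bromosuccinimide (1.0 equiv), THF, −78 → −40 °C, dark
Reagents that add atoms: N-bromosuccinimide, O=C1CCC(=O)N1Br
Why: Electrophilic aromatic bromination occurs at the only free α-position of the electron-rich furan much faster than NBS attacks the unactivated alkenes or the alkyne.

**Step 14**
Reactants: 22 bromofuran enynol
Product: 24 (4R,5R,6S)-8-{[(tert-butyldimethylsilyl)oxy]methyl}-5-{(3R)-3-[(tert-butyldimethylsilyl)oxy]-4-methylpent-4-en-1-yl}-4-ethenyl-2,5-dimethyl-5,6-dihydro-4H-cyclohepta[b]furan-6-ol, via cyclic sodium alkenylalanate 23 (not isolated)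
Conditions: NaAlH2(OCH2CH2OMe)2 (2.2 equiv), THF, −20 → 0 °C; then ZnCl2 (1 equiv), Pd(PPh3)4 (5 mol %), 45 °C
Reagents that add atoms: none
Why: Proposed new method: a one-pot hydroxyl-directed trans-hydroalumination and intramolecular palladium-catalysed alkenyl–heteroaryl coupling that closes the seven-membered ring; the aluminium hydride bound to the C6 oxygen places H on the proximal and Al on the distal alkyne carbon (five-membered alanate 23, Al cis to the carbinol carbon), zerovalent palladium inserts into the furyl carbon–bromine bond (a furyl–palladium species that cannot reach the bystander vinyl or isopropenyl groups in a feasible ring size), and ZnCl2-assisted transmetalation and reductive elimination form C8–C8a with retention, the ring enforcing the cis alkene; the closest known reaction types are the intermolecular Negishi-type coupling of propargyl-alcohol-derived alkenylalanates with aryl halides and intramolecular Negishi or Suzuki ring closures; no stereocentre is made or touched.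

**Step 15**
Reactants: 24 tricyclic furan alcohol; 25 4,4,5,5-tetramethyl-2-vinyl-1,3,2-dioxaborolane
Product: 26 (4R,5R,6S)-8-{[(tert-butyldimethylsilyl)oxy]methyl}-5-{(3R)-3-[(tert-butyldimethylsilyl)oxy]-4-methylpent-4-en-1-yl}-2,5-dimethyl-4-[(E)-2-(4,4,5,5-tetramethyl-1,3,2-dioxaborolan-2-yl)ethenyl]-5,6-dihydro-4H-cyclohepta[b]furan-6-ol
Conditions: second-generation Hoveyda–Grubbs catalyst (10 mol %), 25 (8 equiv), CH2Cl2, 40 °C
Reagents that add atoms: none
Why: Olefin cross-metathesis of the only monosubstituted alkene with excess vinylboronate gives the E-alkenyl boronate; the silyloxy-flanked isopropenyl group and the ring alkene are too hindered to react or ring-close at this temperature.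

**Step 16**
Reactants: 26 alkenyl boronate; 27 3-methylbut-2-enoic acid
Product: 28 (E)-2-[(4R,5R,6S)-8-{[(tert-butyldimethylsilyl)oxy]methyl}-5-{(3R)-3-[(tert-butyldimethylsilyl)oxy]-4-methylpent-4-en-1-yl}-6-hydroxy-2,5-dimethyl-5,6-dihydro-4H-cyclohepta[b]furan-4-yl]ethenyl 3-methylbut-2-enoate
Conditions: Cu(OAc)2 (2 equiv), Et3N (3 equiv), 4 Å molecular sieves, CH2Cl2, air, 25 °C
Reagents that add atoms: none
Why: Chan–Lam–Evans-type copper-mediated oxidative C–O coupling of the alkenyl boronate with the carboxylic acid proceeds with retention of the E geometry, the carboxylate outcompeting the hindered secondary alcohol.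

**Step 17**
Reactants: 28 bis-silyl enol ester
Product: 29 (E)-2-[(4R,5R,6S)-6-hydroxy-5-[(3R)-3-hydroxy-4-methylpent-4-en-1-yl]-8-(hydroxymethyl)-2,5-dimethyl-5,6-dihydro-4H-cyclohepta[b]furan-4-yl]ethenyl 3-methylbut-2-enoate
Conditions: HF·pyridine, pyridine, THF, 0 → 25 °C
Reagents that add atoms: none
Why: Buffered fluoride cleavage of both silyl ethers spares the enol ester and the acid-sensitive furan, and is done before the base-sensitive ene-dione exists.

**Step 18**
Reactants: 29 furan triol
Product: 31 CNP0146349.1, (E)-2-[(1R,2R,3S,7Z)-3-hydroxy-5-(hydroxymethyl)-2-[(3R)-3-hydroxy-4-methylpent-4-en-1-yl]-2-methyl-6-oxo-7-(2-oxopropylidene)cyclohept-4-en-1-yl]ethenyl 3-methylbut-2-enoate, via furan endoperoxide 30 (not isolated)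
Conditions: O2, 5,10,15,20-tetraphenylporphyrin (1 mol %), CH2Cl2, −78 °C, visible light (>500 nm); then Me2S, −78 → 0 °C, dark
Reagents that add atoms: dioxygen, O=O
Why: Photosensitised singlet-oxygen [4+2] cycloaddition across the trisubstituted furan (far faster than the ene reaction of the 1,1-disubstituted alkene), then reductive opening of the endoperoxide by Me2S, gives the ring ketone and the acetyl group with the Z geometry inherited from the furan ring.

**Compound list**
1 | 4-bromofuran-2-carbaldehyde | O=Cc1cc(Br)co1 | starting material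
2 | 4-bromofuran-2-carbaldehyde hydrazone | NN=Cc1cc(Br)co1 | intermediate (not isolated)
3 | 4-bromo-2-methylfuran | Cc1cc(Br)co1 | intermediate
4 | (R)-3-hydroxydihydrofuran-2(3H)-one | O[C@@H]1CCOC1=O | starting material
5 | (R)-3-[(tert-butyldimethylsilyl)oxy]dihydrofuran-2(3H)-one | CC(C)(C)[Si](C)(C)O[C@@H]1CCOC1=O | intermediate
6 | (3R)-3-[(tert-butyldimethylsilyl)oxy]-5-hydroxypentan-2-one (open form of the hemiketal) | CC(=O)[C@H](O[Si](C)(C)C(C)(C)C)CCO | intermediate
7 | (R)-3-[(tert-butyldimethylsilyl)oxy]-4-methylpent-4-en-1-ol | C=C(C)[C@H](O[Si](C)(C)C(C)(C)C)CCO | intermediate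
8 | (R)-tert-butyl[(5-iodo-2-methylpent-1-en-3-yl)oxy]dimethylsilane | C=C(C)[C@H](O[Si](C)(C)C(C)(C)C)CCI | intermediate
9 | (S)-5-(hydroxymethyl)furan-2(5H)-one | O=C1C=C[C@@H](CO)O1 | starting material
10 | (4R,5S)-5-(hydroxymethyl)-4-(5-methylfuran-3-yl)dihydrofuran-2(3H)-one (furyl trans to CH2OH) | Cc1cc([C@H]2CC(=O)O[C@@H]2CO)co1 | intermediate
11 | [(2S,3R)-3-(5-methylfuran-3-yl)-5-oxotetrahydrofuran-2-yl]methyl 4-methylbenzenesulfonate | Cc1cc([C@H]2CC(=O)O[C@@H]2COS(=O)(=O)c2ccc(C)cc2)co1 | intermediate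
12 | mono-alkylated lactone, (2S,3R,4S), side chain trans to furyl | Cc1cc([C@H]2[C@H](CC[C@@H](O[Si](C)(C)C(C)(C)C)C(C)=C)C(=O)O[C@@H]2COS(=O)(=O)c2ccc(C)cc2)co1 | intermediate
13 | quaternary lactone, (2S,3S,4R), methyl trans and side chain cis to furyl | Cc1cc([C@H]2[C@@](C)(CC[C@@H](O[Si](C)(C)C(C)(C)C)C(C)=C)C(=O)O[C@@H]2COS(=O)(=O)c2ccc(C)cc2)co1 | intermediate
14 | diisobutylaluminium lactol alkoxide of 13 | Cc1cc([C@H]2[C@@](C)(CC[C@@H](O[Si](C)(C)C(C)(C)C)C(C)=C)C(O[Al](CC(C)C)CC(C)C)O[C@@H]2COS(=O)(=O)c2ccc(C)cc2)co1 | intermediate (not isolated)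
15 | lactol acetate of 13, (2S,3S,4R), C5 epimers | Cc1cc([C@H]2[C@@](C)(CC[C@@H](O[Si](C)(C)C(C)(C)C)C(C)=C)C(OC(C)=O)O[C@@H]2COS(=O)(=O)c2ccc(C)cc2)co1 | intermediate
16 | tert-butyldimethyl(prop-2-yn-1-yloxy)silane | C#CCO[Si](C)(C)C(C)(C)C | starting material
17 | lithium 3-[(tert-butyldimethylsilyl)oxy]prop-1-yn-1-ide | [Li]C#CCO[Si](C)(C)C(C)(C)C | intermediate (not isolated)
18 | {3-[(tert-butyldimethylsilyl)oxy]prop-1-yn-1-yl}dimethylaluminium | C[Al](C)C#CCO[Si](C)(C)C(C)(C)C | intermediate (not isolated)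
19 | alkynyl tetrahydrofuran, (2S,3R,4R,5R), alkynyl trans to furyl | Cc1cc([C@H]2[C@@](C)(CC[C@@H](O[Si](C)(C)C(C)(C)C)C(C)=C)[C@H](C#CCO[Si](C)(C)C(C)(C)C)O[C@@H]2COS(=O)(=O)c2ccc(C)cc2)co1 | intermediate
20 | 2-(iodomethyl) analogue of 19 | Cc1cc([C@H]2[C@@](C)(CC[C@@H](O[Si](C)(C)C(C)(C)C)C(C)=C)[C@H](C#CCO[Si](C)(C)C(C)(C)C)O[C@@H]2CI)co1 | intermediate (not isolated)
21 | (4R,5R,6R)-1-[(tert-butyldimethylsilyl)oxy]-5-{(3R)-3-[(tert-butyldimethylsilyl)oxy]-4-methylpent-4-en-1-yl}-5-methyl-6-(5-methylfuran-3-yl)oct-7-en-2-yn-4-ol | C=C(C)[C@H](O[Si](C)(C)C(C)(C)C)CC[C@@](C)([C@@H](O)C#CCO[Si](C)(C)C(C)(C)C)[C@@H](C=C)c1coc(C)c1 | intermediate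
22 | (4R,5R,6R)-6-(2-bromo-5-methylfuran-3-yl) analogue of 21 | C=C(C)[C@H](O[Si](C)(C)C(C)(C)C)CC[C@@](C)([C@@H](O)C#CCO[Si](C)(C)C(C)(C)C)[C@@H](C=C)c1c(Br)oc(C)c1 | intermediate
23 | cyclic sodium alkenyl(alkoxy)bis(2-methoxyethoxy)aluminate from 22 | [Na+].C=C(C)[C@H](O[Si](C)(C)C(C)(C)C)CC[C@@](C)([C@H]1O[Al-](OCCOC)(OCCOC)C(CO[Si](C)(C)C(C)(C)C)=C1)[C@@H](C=C)c1c(Br)oc(C)c1 | intermediate (not isolated)
24 | (4R,5R,6S)-8-{[(tert-butyldimethylsilyl)oxy]methyl}-5-{(3R)-3-[(tert-butyldimethylsilyl)oxy]-4-methylpent-4-en-1-yl}-4-ethenyl-2,5-dimethyl-5,6-dihydro-4H-cyclohepta[b]furan-6-ol | C=C(C)[C@H](O[Si](C)(C)C(C)(C)C)CC[C@@]1(C)[C@@H](O)C=C(CO[Si](C)(C)C(C)(C)C)c2oc(C)cc2[C@@H]1C=C | intermediate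
25 | 4,4,5,5-tetramethyl-2-vinyl-1,3,2-dioxaborolane | C=CB1OC(C)(C)C(C)(C)O1 | starting material
26 | (4R,5R,6S) E-alkenyl pinacol boronate of 24 | C=C(C)[C@H](O[Si](C)(C)C(C)(C)C)CC[C@@]1(C)[C@@H](O)C=C(CO[Si](C)(C)C(C)(C)C)c2oc(C)cc2[C@@H]1/C=C/B1OC(C)(C)C(C)(C)O1 | intermediate
27 | 3-methylbut-2-enoic acid | CC(C)=CC(=O)O | starting material
28 | bis-silyl E-enol ester, (4R,5R,6S) | C=C(C)[C@H](O[Si](C)(C)C(C)(C)C)CC[C@@]1(C)[C@@H](O)C=C(CO[Si](C)(C)C(C)(C)C)c2oc(C)cc2[C@@H]1/C=C/OC(=O)C=C(C)C | intermediate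
29 | furan triol E-enol ester, (4R,5R,6S), side-chain carbinol R | C=C(C)[C@H](O)CC[C@@]1(C)[C@@H](O)C=C(CO)c2oc(C)cc2[C@@H]1/C=C/OC(=O)C=C(C)C | intermediate
30 | 2,5-endoperoxide of furan 29 | C=C(C)[C@H](O)CC[C@@]1(C)[C@@H](O)C=C(CO)C23OOC(C)(O2)C=C3[C@@H]1/C=C/OC(=O)C=C(C)C | intermediate (not isolated)
31 | CNP0146349.1 | C=C(C)[C@H](O)CC[C@@]1(C)[C@@H](O)C=C(CO)C(=O)/C(=C\C(C)=O)[C@@H]1/C=C/OC(=O)C=C(C)C | target

**Step count**
Total: 18 steps. Longest linear sequence: 15 steps (steps 2–5, then 8–18, from 4).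

**Three steps most likely to fail**

Step 14 (the proposed new ring closure). The alanate may lose the neighbouring silyloxy group to give an allene, the bromofuran may be reduced, or transmetalation into an eight-membered palladacycle may be slow. The fallback uses known chemistry and sets out from 22: the same hydroalumination is run, but alanate 23 is trapped with 2-isopropoxy-4,4,5,5-tetramethyl-1,3,2-dioxaborolane to give the isolable alkenyl pinacol boronate F1 (boron cis to the carbinol carbon). A standard intramolecular Suzuki–Miyaura coupling (PdCl2(dppf), K3PO4, THF/H2O, 40 °C) then returns to 24.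

Step 6 (electrochemical conjugate arylation). Protodebromination or homocoupling of 3, cathodic reduction of the butenolide, or base-induced epimerisation of 9 could erode yield. The fallback sets out from 3 and 9 and replaces electrochemistry by rhodium catalysis: 3 is lithiated with n-BuLi at −78 °C to (5-methylfuran-3-yl)lithium F2, which is quenched with B(OMe)3 and aqueous acid to give (5-methylfuran-3-yl)boronic acid F3. Hayashi–Miyaura-type 1,4-addition of F3 to unprotected 9 ([Rh(OH)(cod)]2, dioxane/H2O, 40 °C, again anti to the hydroxymethyl group) returns to 10.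

Step 11 (oxocarbenium alkynylation). The cation sits next to a quaternary carbon, and the nucleophile could enter on the furyl face and give the C5 epimer. The fallback sets out from 13 and inverts the order of bond formation: lithium acetylide 17 adds to the lactone at −78 °C to give the alkynyl hemiketal F4, and ionic reduction (Et3SiH, BF3·OEt2, CH2Cl2, −78 → −40 °C) then delivers hydride instead of carbon to the same cation face. This leaves the alkynyl group on the other face from the one the direct alkynylation gave, and the sequence returns to 19.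

**Further compounds**
F1 | step 14 | (4S,5R,6R)-6-(2-bromo-5-methylfuran-3-yl)-1-[(tert-butyldimethylsilyl)oxy]-5-{(3R)-3-[(tert-butyldimethylsilyl)oxy]-4-methylpent-4-en-1-yl}-5-methyl-2-(4,4,5,5-tetramethyl-1,3,2-dioxaborolan-2-yl)octa-2,7-dien-4-ol (boron cis to C4) | C=C(C)[C@H](O[Si](C)(C)C(C)(C)C)CC[C@@](C)([C@@H](O)/C=C(\B1OC(C)(C)C(C)(C)O1)CO[Si](C)(C)C(C)(C)C)[C@@H](C=C)c1c(Br)oc(C)c1
F2 | step 6 | (5-methylfuran-3-yl)lithium | [Li]c1coc(C)c1
F3 | step 6 | (5-methylfuran-3-yl)boronic acid | Cc1cc(B(O)O)co1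
F4 | step 11 | alkynyl hemiketal of lactone 13 (2-hydroxy-2-alkynyl tetrahydrofuran, anomers) | Cc1cc([C@H]2[C@@](C)(CC[C@@H](O[Si](C)(C)C(C)(C)C)C(C)=C)C(O)(C#CCO[Si](C)(C)C(C)(C)C)O[C@@H]2COS(=O)(=O)c2ccc(C)cc2)co1
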